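Early on both runs climb fast: Saturday's flask holds 35% J at 1.33 h, Sunday's 33% at 0.250 h, and then each flattens. You are asked about Saturday's flask, followed further.

| flask | E | L | Z | temperature | remark | time |
|---|---|---|---|---|---|---|
| Saturday's | 1.5 M | 1.1 equiv | 0.23 mol% | 35 °C | the very flask that is asked about, followed so far |  |
| Sunday's | 1.5 M | 1.7 equiv | 0.23 mol% | 41 °C | run made earlier |  |
| flask | 1.5 M | 1.10 equiv | 0.23 mol% | 35 °C |  | 30 h |

- Saturday's (time / h: J / %): 1.33: 35; 3.00: 37; 8.00: 38; 20.0: 35
- Sunday's (time / h: J / %): 0.250: 33; 0.500: 39; 1.33: 47; 3.00: 48

(each reading ± 1.5 percentage points)

- winter: at 30 h take out 90% of the J then present, then wait 30 h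
- autumn: at 30 h add Z, 100% of the amount charged, then wait 30 h
- summer: at 30 h raise the temperature by 15 K, then wait 30 h
- dusk: change nothing and wait 30 h more

- what is taken out of J is counted as made
- additions bring no volume worth counting

* J, in percent of the E first charged, at 30 h
* the option that brings most further J ("none" if no option brings more than 2 percentage points) (winter / autumn / summer / dusk / none)
* J present, with what was taken out counted in, in percent of the E first charged, after winter
* J present, with what was taken out counted in, in percent of the E first charged, after summer

Start with the stop. Saturday's readings from 3.00 h to 20.0 h average 36.7%, with no trend beyond the scatter, so I commit to that for J at 30 h.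

Next, the balance. E is the limiting reagent, since L stands at 1.1 equiv per E. A fraction y of E turned to J therefore leaves one minus y of E, and the equivalents of L minus y of L.

Put those amounts into mass action. The stall quotient, J divided by the product of E and L as molarities at the stop, reads 0.526 /M on Saturday's run. Sunday's last two readings average 47.5% and give 0.492 /M, close to it.

Now use it. Winter leaves E and L in Saturday's flask as they stand and cuts the quotient to 0.0526 /M. If the stall quotient were the equilibrium constant, the flask would run again and winter would pay.

That is the weak link. A flask started without J whose catalyst stops working also shows a quotient, one below the constant. So I reforge the reading: in a flask started without J, the stall quotient is a floor under the constant, and it may lie below it. Winter pays if the catalyst lives, autumn if the quotient sits below the constant, and the two quotients, both read at 1.5 M E, do not part those cases.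

The forecast chooses: 36.5% now, winter best, 52% after winter, 36% after summer. Its grounds: “I lean towards equilibrium, but only narrowly.”

The flask gives 37.0%, and autumn is best, adding 6.6 percentage points; winter ends at 37.0% and summer at 37.0%.

    E + L + Z ⇌ Z + J (K = 0.850 /M, k = 0.0600 /M²/s, Ea = 46.0 kJ/mol, ΔH = −9.00 kJ/mol)
    Z → X (k = 3.30 × 10⁻⁴ /s, Ea = 86.0 kJ/mol)
    E + Z → D (k = 6.00 × 10⁻⁵ /M/s, Ea = 75.0 kJ/mol)
    (constants at 35 °C)

The flask's stall quotient, 0.537 /M, lies below the constant 0.85 /M. A second flask, this recipe with 2.5 M E, stops at 52.3% with a quotient of 0.761 /M. In the asked flask, the forward step alone, its way back not counted and the other concentrations held at their charge, gives E a half-life of 0.56 h, while Z's half-life towards X at 0.241 h is of like size, 0.58 h. At 30.0 h the catalyst charged stands in that flask as X 82.8%, D 17.2% and Z 0%.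

The runs were generated by integration from invented constants, and the scatter is random.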